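**Plan**

- The target has a 4-hydroxybenzoate on O3 of the lower (catechin) unit. The retrosynthesis cuts first nine O–benzyl bonds and a C8–Br cap, then the interflavan bond C4(upper)–C8(lower), then the C3–C4 and O1–C8a bonds of the lower ring C together.
- Forward, the lower ring C is closed in one flask onto a fluorinated ring A benzyl unit (benzylzinc addition to an α-aroyloxy aldehyde, 1,2-acyl shift, SNAr). The upper unit is then joined at its C4, and one hydrogenolysis removes all benzyl groups and the bromine.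
- Enabling feature: ring A of the lower unit is a phloroglucinol ring. C8a lies meta to the oxygens on C5 and C7, so a C8a–F bond is open to an alkoxide, while C4 on the neighbouring C4a can be a benzylic zinc nucleophile. The vicinal oxygens on C2 and C3 let the target's own aroyl group move from the C2 oxygen to the C3 oxygen, which frees O1 and masks O3.
- Stereochemistry: lower C2 from a lipase resolution of an aryl vinyl carbinol; lower C3 by Felkin–Anh (Cornforth) addition anti to the acyloxy group; upper C2 and C3 from (−)-epicatechin; upper C4 by attack anti to the 3-hydroxyl.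

Key step: step 9

Remark on the chemistry: 1,3,5-trifluorobenzene, 3,4-bis(benzyloxy)benzaldehyde, 4-(benzyloxy)benzoyl chloride and (−)-epicatechin are taken as commercial; benzyl ethers are used throughout so that one hydrogenolysis ends the route.

**Route**

Step 1
Reactants: 1 1,3,5-trifluorobenzene
Product: 2 1,3-bis(benzyloxy)-5-fluorobenzene
Conditions: BnOH (2.1 equiv), NaH, DMF, 0 → 80 °C
Reagents that add atoms: benzyl alcohol OCc1ccccc1
Why: Twofold nucleophilic aromatic substitution (SNAr) by benzyloxide should stop after two exchanges because each alkoxy group slows the next one; no stereocenter.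

Step 2
Reactants: 2 1,3-bis(benzyloxy)-5-fluorobenzene
Product: 4 2,4-bis(benzyloxy)-6-fluorobenzaldehyde, via aryl iminium chloride 3 (not isolated)
Conditions: POCl3, DMF, 0 → 60 °C; then aq NaOAc
Reagents that add atoms: N,N-dimethylformamide CN(C)C=O; water O
Why: Vilsmeier–Haack formylation should enter para to one benzyloxy group and ortho to the other and to the small fluorine, the position between the two benzyloxy groups being the more hindered; no stereocenter.

Step 3
Reactants: 4 2,4-bis(benzyloxy)-6-fluorobenzaldehyde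
Product: 5 [2,4-bis(benzyloxy)-6-fluorophenyl]methanol
Conditions: NaBH4, THF–MeOH, 0 °C
Reagents that add atoms: none
Why: Hydride reduction of the aldehyde by NaBH4; no stereocenter.

Step 4
Reactants: 5 [2,4-bis(benzyloxy)-6-fluorophenyl]methanol
Product: 6 1,5-bis(benzyloxy)-2-(chloromethyl)-3-fluorobenzene
Conditions: SOCl2, 2,6-lutidine, CH2Cl2, −20 → 0 °C; used crude
Reagents that add atoms: thionyl chloride O=S(Cl)Cl
Why: Chlorodehydroxylation through the chlorosulfite at the electron-rich benzylic carbon, the base taking up HCl; no stereocenter.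

Step 5
Reactants: 7 3,4-bis(benzyloxy)benzaldehyde
Product: 8 rac-1-[3,4-bis(benzyloxy)phenyl]prop-2-en-1-ol
Conditions: CH2=CHMgBr, THF, −78 → 0 °C; aq NH4Cl
Reagents that add atoms: vinylmagnesium bromide C=C[Mg]Br
Why: Grignard 1,2-addition to the aldehyde gives the racemic carbinol, whose stereocenter is resolved in step 6.

Step 6
Reactants: 8 rac-1-[3,4-bis(benzyloxy)phenyl]prop-2-en-1-ol
Product: 9 (1S)-1-[3,4-bis(benzyloxy)phenyl]prop-2-en-1-ol
Conditions: immobilised Candida antarctica lipase B, vinyl acetate (0.6 equiv), toluene, 30 °C, run past half conversion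
Reagents that add atoms: none
Why: Enzymatic kinetic resolution by lipase transesterification should acylate the R alcohol (large aryl, medium vinyl) and leave the S alcohol, which becomes C2 of the lower unit.

Step 7
Reactants: 9 (1S)-1-[3,4-bis(benzyloxy)phenyl]prop-2-en-1-ol; 10 4-(benzyloxy)benzoyl chloride
Product: 11 (1S)-1-[3,4-bis(benzyloxy)phenyl]prop-2-en-1-yl 4-(benzyloxy)benzoate
Conditions: Et3N, DMAP (cat.), CH2Cl2, 0 °C
Reagents that add atoms: none
Why: DMAP-catalysed O-acylation takes place at oxygen only and leaves the stereocenter untouched.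

Step 8
Reactants: 11 (1S)-1-[3,4-bis(benzyloxy)phenyl]prop-2-en-1-yl 4-(benzyloxy)benzoate
Product: 13 (1R)-1-[3,4-bis(benzyloxy)phenyl]-2-oxoethyl 4-(benzyloxy)benzoate, via ozonide 12 (not isolated)
Conditions: O3, CH2Cl2, −78 °C (indicator dye); then Me2S, −78 → 0 °C; used crude
Reagents that add atoms: ozone [O-][O+]=O
Why: Ozonolysis with reductive work-up cleaves the terminal alkene under neutral cold conditions, so the benzylic stereocenter should be kept (the descriptor changes from S to R only through the priority rules).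

Step 9
Reactants: 6 1,5-bis(benzyloxy)-2-(chloromethyl)-3-fluorobenzene; 13 (1R)-1-[3,4-bis(benzyloxy)phenyl]-2-oxoethyl 4-(benzyloxy)benzoate
Product: 17 (2R,3S)-5,7-bis(benzyloxy)-2-[3,4-bis(benzyloxy)phenyl]-3,4-dihydro-2H-chromen-3-yl 4-(benzyloxy)benzoate, via benzylzinc chloride 14 (not isolated), via zinc alkoxide 15 (not isolated), via potassium alkoxide 16 (not isolated)
Conditions: Zn dust, LiCl, THF, 25 °C; then 13, MgCl2, −20 → 0 °C; then KN(SiMe3)2, 18-crown-6, DMPU, 0 → 50 °C
Reagents that add atoms: none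
Why: Proposed new method: zinc inserts into the benzylic C–Cl bond of 6, and the benzylzinc chloride 14 adds to the aldehyde of 13 from the face anti to the aroyloxy group (polar Felkin–Anh, i.e. Cornforth, arrangement; the ester oxygen does not chelate), which forms C3–C4 and sets C3 as S from the R centre at C2 (anti adduct 15). When potassium replaces zinc, the C3 alkoxide adds to the neighbouring ester and the aroyl group moves from the C2 oxygen to the C3 oxygen through a five-membered orthoester anion, which frees the more stable benzylic alkoxide 16 and masks O3 as the very ester the target carries. Alkoxide 16 then attacks the fluorine-bearing ring carbon next to the benzylic carbon and fluoride leaves (6-exo addition–elimination, SNAr), which forms O1–C8a and closes the dihydropyran ring C; that carbon is meta to both benzyloxy groups and so is not deactivated by them. The closest known reaction types are the MgCl2-promoted addition of benzylic zinc chlorides to aldehydes, the base-induced 1,2-acyl shift of diol monoesters and the chroman synthesis by intramolecular SNAr of 3-(2-fluoroaryl)propan-1-olates; their union in one flask, with the acyl shift as the switch between the two alkoxides, has not been shown. C2 keeps its configuration because its C–O bond is never broken and no base meets the aldehyde before the addition. The step needs arylation of O1 and not of O3 (six- against five-membered ring) and one site on the arene: the acyl-shift equilibrium holds the charge on the benzylic oxygen, the six-membered closure runs through a chair-like transition state with the aryl and aroyloxy groups equatorial, and the single C–F bond fixes C8a.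

Step 10
Reactants: 18 (−)-epicatechin
Product: 19 5,7,3',4'-tetra-O-benzyl-(−)-epicatechin
Conditions: BnBr, K2CO3, DMF, 0 °C → rt
Reagents that add atoms: benzyl bromide BrCc1ccccc1
Why: Williamson O-benzylation of the four phenols, which are far more acidic than the secondary alcohol that stays free; no stereocenter is touched.

Step 11
Reactants: 19 5,7,3',4'-tetra-O-benzyl-(−)-epicatechin
Product: 20 (2R,3R,4S)-5,7-bis(benzyloxy)-2-[3,4-bis(benzyloxy)phenyl]-4-(2-ethoxyethoxy)-3,4-dihydro-2H-chromen-3-ol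
Conditions: DDQ, 2-ethoxyethanol, CH2Cl2, rt
Reagents that add atoms: 2-ethoxyethanol CCOCCO
Why: Benzylic oxidation by DDQ (hydride abstraction at C4, assisted by the ring A ethers) gives the C4 cation, which the alcohol should trap anti to the axial 3-hydroxyl and so set C4 as 4β.

Step 12
Reactants: 20 (2R,3R,4S)-5,7-bis(benzyloxy)-2-[3,4-bis(benzyloxy)phenyl]-4-(2-ethoxyethoxy)-3,4-dihydro-2H-chromen-3-ol
Product: 21 (2R,3R,4S)-5,7-bis(benzyloxy)-2-[3,4-bis(benzyloxy)phenyl]-8-bromo-4-(2-ethoxyethoxy)-3,4-dihydro-2H-chromen-3-ol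
Conditions: NBS, CH2Cl2, −40 → 0 °C
Reagents that add atoms: N-bromosuccinimide O=C1CCC(=O)N1Br
Why: Electrophilic aromatic bromination should take C8 and not the more hindered C6 between two benzyloxy groups, and the bromine then blocks self-condensation in step 13; no stereocenter is touched.

Step 13
Reactants: 17 (2R,3S)-5,7-bis(benzyloxy)-2-[3,4-bis(benzyloxy)phenyl]-3,4-dihydro-2H-chromen-3-yl 4-(benzyloxy)benzoate; 21 (2R,3R,4S)-5,7-bis(benzyloxy)-2-[3,4-bis(benzyloxy)phenyl]-8-bromo-4-(2-ethoxyethoxy)-3,4-dihydro-2H-chromen-3-ol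
Product: 22 protected dimer (ester on the lower unit)
Conditions: Me3SiOTf (0.2 equiv), CH2Cl2, −78 → −40 °C
Reagents that add atoms: none
Why: Lewis-acid ionisation of the C4 ether gives the ring A-stabilised C4 cation, which alkylates C8 of 17 (Friedel–Crafts-type interflavan coupling) anti to the axial 3-hydroxyl and so sets the upper C4 as 4β, C6 of 17 being shielded by two benzyloxy groups.

Step 14
Reactants: 22 protected dimer
Product: 23 target
Conditions: H2 (1 atm), Pd(OH)2/C, Et3N (1 equiv), THF–MeOH–H2O, rt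
Reagents that add atoms: none
Why: Hydrogenolysis over Pd(OH)2/C should remove the nine benzyl groups and the aryl bromine in one operation without touching the aryl ester or any stereocenter, the amine taking up HBr.

**Compound list**

1 | 1,3,5-trifluorobenzene | Fc1cc(F)cc(F)c1 | starting material
2 | 1,3-bis(benzyloxy)-5-fluorobenzene | Fc1cc(OCc2ccccc2)cc(OCc2ccccc2)c1 | intermediate
3 | N-{[2,4-bis(benzyloxy)-6-fluorophenyl]methylidene}-N-methylmethanaminium chloride | C[N+](C)=Cc1c(F)cc(OCc2ccccc2)cc1OCc1ccccc1.[Cl-] | intermediate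
4 | 2,4-bis(benzyloxy)-6-fluorobenzaldehyde | O=Cc1c(F)cc(OCc2ccccc2)cc1OCc1ccccc1 | intermediate
5 | [2,4-bis(benzyloxy)-6-fluorophenyl]methanol | OCc1c(F)cc(OCc2ccccc2)cc1OCc1ccccc1 | intermediate
6 | 1,5-bis(benzyloxy)-2-(chloromethyl)-3-fluorobenzene | ClCc1c(F)cc(OCc2ccccc2)cc1OCc1ccccc1 | intermediate
7 | 3,4-bis(benzyloxy)benzaldehyde | O=Cc1ccc(OCc2ccccc2)c(OCc2ccccc2)c1 | starting material
8 | rac-1-[3,4-bis(benzyloxy)phenyl]prop-2-en-1-ol | C=CC(O)c1ccc(OCc2ccccc2)c(OCc2ccccc2)c1 | intermediate
9 | (1S)-1-[3,4-bis(benzyloxy)phenyl]prop-2-en-1-ol | C=C[C@H](O)c1ccc(OCc2ccccc2)c(OCc2ccccc2)c1 | intermediate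
10 | 4-(benzyloxy)benzoyl chloride | O=C(Cl)c1ccc(OCc2ccccc2)cc1 | starting material
11 | (1S)-1-[3,4-bis(benzyloxy)phenyl]prop-2-en-1-yl 4-(benzyloxy)benzoate | C=C[C@H](OC(=O)c1ccc(OCc2ccccc2)cc1)c1ccc(OCc2ccccc2)c(OCc2ccccc2)c1 | intermediate
12 | (R)-[3,4-bis(benzyloxy)phenyl](1,2,4-trioxolan-3-yl)methyl 4-(benzyloxy)benzoate (secondary ozonide, both epimers at the trioxolane carbon) | O=C(O[C@H](c1ccc(OCc2ccccc2)c(OCc2ccccc2)c1)C1OCOO1)c1ccc(OCc2ccccc2)cc1 | intermediate
13 | (1R)-1-[3,4-bis(benzyloxy)phenyl]-2-oxoethyl 4-(benzyloxy)benzoate | O=C[C@H](OC(=O)c1ccc(OCc2ccccc2)cc1)c1ccc(OCc2ccccc2)c(OCc2ccccc2)c1 | intermediate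
14 | [2,4-bis(benzyloxy)-6-fluorobenzyl]zinc chloride | Cl[Zn]Cc1c(F)cc(OCc2ccccc2)cc1OCc1ccccc1 | intermediate
15 | chlorozinc (1R,2S)-1-[3,4-bis(benzyloxy)phenyl]-3-[2,4-bis(benzyloxy)-6-fluorophenyl]-1-{[4-(benzyloxy)benzoyl]oxy}propan-2-olate (anti adduct) | O=C(O[C@H](c1ccc(OCc2ccccc2)c(OCc2ccccc2)c1)[C@H](Cc1c(F)cc(OCc2ccccc2)cc1OCc1ccccc1)O[Zn]Cl)c1ccc(OCc2ccccc2)cc1 | intermediate
16 | potassium (1R,2S)-1-[3,4-bis(benzyloxy)phenyl]-3-[2,4-bis(benzyloxy)-6-fluorophenyl]-2-{[4-(benzyloxy)benzoyl]oxy}propan-1-olate | [K+].[O-][C@H](c1ccc(OCc2ccccc2)c(OCc2ccccc2)c1)[C@H](Cc1c(F)cc(OCc2ccccc2)cc1OCc1ccccc1)OC(=O)c1ccc(OCc2ccccc2)cc1 | intermediate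
17 | (2R,3S)-5,7-bis(benzyloxy)-2-[3,4-bis(benzyloxy)phenyl]-3,4-dihydro-2H-chromen-3-yl 4-(benzyloxy)benzoate | O=C(O[C@H]1Cc2c(OCc3ccccc3)cc(OCc3ccccc3)cc2O[C@@H]1c1ccc(OCc2ccccc2)c(OCc2ccccc2)c1)c1ccc(OCc2ccccc2)cc1 | intermediate
18 | (−)-epicatechin, (2R,3R) | O[C@@H]1Cc2c(O)cc(O)cc2O[C@@H]1c1ccc(O)c(O)c1 | starting material
19 | 5,7,3',4'-tetra-O-benzyl-(−)-epicatechin, (2R,3R) | O[C@@H]1Cc2c(OCc3ccccc3)cc(OCc3ccccc3)cc2O[C@@H]1c1ccc(OCc2ccccc2)c(OCc2ccccc2)c1 | intermediate
20 | (2R,3R,4S)-5,7-bis(benzyloxy)-2-[3,4-bis(benzyloxy)phenyl]-4-(2-ethoxyethoxy)-3,4-dihydro-2H-chromen-3-ol (4β-ether, trans to the 3-hydroxyl) | CCOCCO[C@H]1c2c(OCc3ccccc3)cc(OCc3ccccc3)cc2O[C@H](c2ccc(OCc3ccccc3)c(OCc3ccccc3)c2)[C@@H]1O | intermediate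
21 | (2R,3R,4S)-5,7-bis(benzyloxy)-2-[3,4-bis(benzyloxy)phenyl]-8-bromo-4-(2-ethoxyethoxy)-3,4-dihydro-2H-chromen-3-ol | CCOCCO[C@H]1c2c(OCc3ccccc3)cc(OCc3ccccc3)c(Br)c2O[C@H](c2ccc(OCc3ccccc3)c(OCc3ccccc3)c2)[C@@H]1O | intermediate
22 | protected dimer; upper unit 2R,3R with the C4–C8 bond trans to the 3-hydroxyl, lower unit 2R,3S with the ester on its O3 | O=C(O[C@H]1Cc2c(OCc3ccccc3)cc(OCc3ccccc3)c([C@H]3c4c(OCc5ccccc5)cc(OCc5ccccc5)c(Br)c4O[C@H](c4ccc(OCc5ccccc5)c(OCc5ccccc5)c4)[C@@H]3O)c2O[C@@H]1c1ccc(OCc2ccccc2)c(OCc2ccccc2)c1)c1ccc(OCc2ccccc2)cc1 | intermediate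
23 | (2R,3S)-2-(3,4-dihydroxyphenyl)-8-[(2R,3R,4R)-2-(3,4-dihydroxyphenyl)-3,5,7-trihydroxy-3,4-dihydro-2H-chromen-4-yl]-5,7-dihydroxy-3,4-dihydro-2H-chromen-3-yl 4-hydroxybenzoate | O=C(O[C@H]1Cc2c(O)cc(O)c([C@H]3c4c(O)cc(O)cc4O[C@H](c4ccc(O)c(O)c4)[C@@H]3O)c2O[C@@H]1c1ccc(O)c(O)c1)c1ccc(O)cc1 | target

**Count and risks**

Total step count: 14. Longest linear sequence: 7 steps (steps 5, 6, 7, 8, 9, 13, 14; the arm through steps 1–4 is equally long).

Steps most likely to fail:

1. Step 9 (proposed new method). What may go wrong: ring closure by the C3 alkoxide before or instead of the acyl shift (five-membered ring); chelation-controlled addition giving the syn adduct; base-induced epimerisation of the aldehyde at C2; intermolecular acyl transfer in the basic second stage. Fallback with known chemistry, a relay from the chiral pool: commercial (+)-catechin is O-benzylated at its four phenols (BnBr, K2CO3, DMF) to 5,7,3',4'-tetra-O-benzyl-(+)-catechin F1, and F1 is acylated at O3 with acid chloride 10 (Et3N, DMAP, CH2Cl2). The fallback sets out from 10 and comes back to the route at 17.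

2. Step 13. What may go wrong: self-condensation of the C4 cation, attack at C6 of 17, or slow capture by the acylated nucleophile with elimination of the cation to the flav-3-ene. Fallback, a change of activation from a hard Lewis acid on a C4 ether to a thiophilic silver salt on a C4 thioether: 21 is treated with 1,3-benzothiazole-2-thiol and BF3·OEt2 in CH2Cl2 to give the 4β-(1,3-benzothiazol-2-ylsulfanyl) analogue of 21 F2 (thiol enters anti to the 3-hydroxyl), and F2 is coupled with 17 by AgBF4 in THF at 0 °C. The fallback sets out from 21 and comes back at 22.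

3. Step 8. What may go wrong: attack of ozone on the electron-rich benzyloxy rings and epimerisation of the α-aryl-α-acyloxy aldehyde during isolation. Fallback, glycol cleavage in place of ozonide chemistry: 11 is dihydroxylated (OsO4 cat., N-methylmorpholine N-oxide, acetone–water) to (1R)-1-[3,4-bis(benzyloxy)phenyl]-2,3-dihydroxypropyl 4-(benzyloxy)benzoate F3, and F3 is cleaved at once with NaIO4 in buffered THF–water at 0 °C (pH 7, to suppress acyl shift in the diol), the crude aldehyde going straight into step 9. The fallback sets out from 11 and comes back at 13.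

**Further compounds**

F1 | step 9 | 5,7,3',4'-tetra-O-benzyl-(+)-catechin, (2R,3S) | O[C@H]1Cc2c(OCc3ccccc3)cc(OCc3ccccc3)cc2O[C@@H]1c1ccc(OCc2ccccc2)c(OCc2ccccc2)c1
F2 | step 13 | 4-(1,3-benzothiazol-2-ylsulfanyl)-5,7-bis(benzyloxy)-2-[3,4-bis(benzyloxy)phenyl]-8-bromo-3,4-dihydro-2H-chromen-3-ol, 2R,3S, thioether at C4 β and trans to the 3-hydroxyl | c1ccc2sc(S[C@H]3c4c(OCc5ccccc5)cc(OCc5ccccc5)c(Br)c4O[C@H](c4ccc(OCc5ccccc5)c(OCc5ccccc5)c4)[C@@H]3O)nc2c1
F3 | step 8 | (1R)-1-[3,4-bis(benzyloxy)phenyl]-2,3-dihydroxypropyl 4-(benzyloxy)benzoate (both C2 epimers) | OCC(O)[C@H](OC(=O)c1ccc(OCc2ccccc2)cc1)c1ccc(OCc2ccccc2)c(OCc2ccccc2)c1
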